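**Plan**
1. Retrosynthetic cuts: C14–C15 (CHBr carbon to the CMe2–O carbon; this closes the macrolide), the benzylic C1–aryl bond (allyl–aryl Suzuki–Miyaura coupling), C12–C13 (allyl cuprate) and the C2–C7 bond of ring A (cation–olefin cyclisation). All C–Br and C–O stereocentres trace back to epoxides of a farnesyl chain.
2. Enabling feature: C15 is a fully substituted, acetone-like carbon (two methyls plus the lactone oxygen of the 16-membered benzoate macrolide) next to the heteroatom-bearing C14. C15 can therefore be a tertiary α-acyloxy radical/alkylchromium made by decarboxylation of a 2-(aroyloxy)isobutyric acid, and C14 its aldehyde acceptor, so the hindered tertiary ester is never made by macrolactonisation.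
3. Forward order: farnesyl acetate → C12 oxidation → C6–C7 epoxide → bromohydrin → bromonium cyclisation (ring A, cyclohexene) → C10–C11 epoxide → allyl extension → bromohydrin → arylation at C1 → C14 aldehyde → macrocyclisation at C14–C15 → ketone → alcohol → bromide → desilylation.
4. Stereochemistry: C6/C7 from a Shi epoxide (bromide inversion at C6, then enantiospecific anti opening of the bromonium ion at C7); C10/C11 from a Sharpless epoxide opened by bromide with inversion at C10; C14 from a CBS reduction, then bromide introduction with double inversion through the neighbouring benzoate.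

Key step: step 17

Remark: terpenoid carbons are numbered C1–C15 as in a geranylgeranyl chain (C1 benzylic CH2, C2=C3 ring alkene, C6 CHBr and C7 quaternary carbon of ring A, C10 CHBr, C11 carbinol, C14 CHBr, C15 the CMe2 carbon on the lactone oxygen); the farnesyl intermediates use the same numbers.

Step 1
Reactants: 1 (2E,6E)-farnesyl acetate
Product: 2 (2E,6E,10E)-12-hydroxyfarnesyl acetate
Conditions: SeO2 (cat.), t-BuOOH, salicylic acid (cat.), CH2Cl2, rt
Reagents that add atoms: tert-butyl hydroperoxide, CC(C)(C)OO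
Why: Selenium dioxide allylic oxidation (ene reaction, then [2,3]-shift) should hydroxylate the (E)-methyl of the terminal isopropylidene group, because the C2–C3 alkene is deactivated by the allylic acetate and the terminal alkene is the most reactive, and the sigmatropic step fixes the (10E) geometry.

Step 2
Reactants: 2 (2E,6E,10E)-12-hydroxyfarnesyl acetate
Product: 3 12-O-TBDPS ether of 2
Conditions: t-BuPh2SiCl, imidazole, DMF, rt
Reagents that add atoms: tert-butyl(chloro)diphenylsilane, CC(C)(C)[Si](Cl)(c1ccccc1)c1ccccc1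
Why: Standard silylation of the primary allylic alcohol, which also makes the C10–C11 alkene electron-poorer and sterically shielded for the next step.

Step 3
Reactants: 3 12-O-TBDPS ether
Product: 4 (6R,7R)-6,7-epoxide
Conditions: D-fructose-derived ketone catalyst of the Shi epoxidation (0.3 equiv), KHSO5 (Oxone), K2CO3, Bu4NHSO4, MeCN/CH2(OMe)2/aq. Na2B4O7 buffer, 0 °C
Reagents that add atoms: potassium peroxymonosulfate, [K+].[O-]S(=O)(=O)OO
Why: Shi asymmetric epoxidation should take place only at the C6–C7 alkene, the one trisubstituted alkene without an allylic oxygen substituent, and the D-fructose-derived dioxirane should give the (R,R)-epoxide through the spiro transition state usual for (E)-trisubstituted alkenes.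

Step 4
Reactants: 4 (6R,7R)-6,7-epoxide
Product: 5 (6S,7R)-6-bromo-7-hydroxy compound
Conditions: Li2NiBr4, THF, 0 °C to rt
Reagents that add atoms: dilithium tetrabromonickelate, [Li+].[Li+].Br[Ni-2](Br)(Br)Br
Why: SN2 opening of the trisubstituted epoxide by bromide under near-neutral conditions should occur at the less substituted C6 with inversion, setting (6S)-Br and leaving the (7R) tertiary alcohol.

Step 5
Reactants: 5 (6S,7R)-bromohydrin
Product: 6 ring A allylic acetate, (6S,7S)
Conditions: Tf2O, 2,6-di-tert-butyl-4-methylpyridine, CH2Cl2, −78 to −40 °C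
Reagents that add atoms: none
Why: Ionisation of the tertiary alcohol with anchimeric help from the neighbouring bromine should give the enantiopure bromonium ion, which C2 of the C2–C3 alkene opens at C7 anti to bromine through a chair transition state (bromonium-initiated cation–olefin cyclisation), so C7 becomes (S) with C6 untouched, and loss of the C2 proton from the tertiary C3 cation, for which the acetate carbonyl is placed as an internal base in a six-membered arrangement, should give the tetrasubstituted ring alkene.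

Step 6
Reactants: 6 ring A allylic acetate
Product: 7 ring A acetate with free (E)-allylic alcohol at C12
Conditions: Bu4NF, AcOH, THF, 0 °C to rt
Reagents that add atoms: none
Why: Acetic-acid-buffered fluoride desilylation should remove the silyl ether without touching the acetate or the hindered secondary bromide.

Step 7
Reactants: 7 allylic alcohol
Product: 8 (10S,11S)-epoxy alcohol
Conditions: Ti(OiPr)4, L-(+)-diethyl tartrate, t-BuOOH, 4 Å sieves, CH2Cl2, −20 °C
Reagents that add atoms: tert-butyl hydroperoxide, CC(C)(C)OO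
Why: Sharpless asymmetric epoxidation acts only on the alkene of the free allylic alcohol (the ring alkene carries an acetate) and with L-(+)-tartrate should give the (2S,3S)-epoxy alcohol, so C10 and C11 are both (S) under reagent control.

Step 8
Reactants: 8 (10S,11S)-epoxy alcohol, 9 allylmagnesium bromide
Product: 11 (10S,11S)-epoxide carrying the C12–C14 butenyl chain, via epoxy triflate 10 (not isolated)
Conditions: Tf2O, 2,6-lutidine, CH2Cl2, −78 °C; then (CH2=CHCH2)2CuMgBr (from 9 and CuI), THF/Et2O, −78 °C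
Reagents that add atoms: none
Why: SN2 displacement of the primary epoxy triflate by the allyl cuprate, faster at −78 °C than attack on the epoxide, the acetate or the secondary bromide, adds C13 and C14 without touching a stereocentre.

Step 9
Reactants: 11 (10S,11S)-epoxide
Product: 12 (10R,11S)-10-bromo-11-hydroxy compound
Conditions: Li2NiBr4, THF, 0 °C to rt
Reagents that add atoms: dilithium tetrabromonickelate, [Li+].[Li+].Br[Ni-2](Br)(Br)Br
Why: As in step 4, bromide should open the epoxide by SN2 at the secondary C10 with inversion, giving the (10R)-bromide and the (11S) tertiary alcohol.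

Step 10
Reactants: 12 (10R,11S)-bromohydrin
Product: 13 11-O-triethylsilyl ether
Conditions: Et3SiOTf, 2,6-lutidine, CH2Cl2, −78 to 0 °C
Reagents that add atoms: triethylsilyl trifluoromethanesulfonate, CC[Si](CC)(CC)OS(=O)(=O)C(F)(F)F
Why: Silylation of the hindered tertiary alcohol prevents later lactol formation with the C14 aldehyde and base-induced re-closure of the bromohydrin to the epoxide.

Step 11
Reactants: 14 3-bromo-4-hydroxybenzoic acid
Product: 16 3-bromo-4-(triisopropylsilyloxy)benzoic acid, via bis-silylated benzoate 15 (not isolated)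
Conditions: i-Pr3SiCl (2.2 equiv), imidazole, DMF, rt; then K2CO3, MeOH/THF/H2O, 0 °C
Reagents that add atoms: chlorotriisopropylsilane, CC(C)[Si](Cl)(C(C)C)C(C)C
Why: Both OH groups are silylated and the far more labile silyl ester is then hydrolysed selectively, leaving the phenol as its bulky silyl ether.

Step 12
Reactants: 16 3-bromo-4-(triisopropylsilyloxy)benzoic acid, 17 tert-butyl 2-hydroxy-2-methylpropanoate
Product: 19 tertiary benzoate diester, via acid chloride 18 (not isolated)
Conditions: (COCl)2, DMF (cat.), CH2Cl2, 0 °C to rt; then 17, Et3N, DMAP, toluene, 60 °C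
Reagents that add atoms: none
Why: DMAP-catalysed acylation of the tertiary α-hydroxy ester by the aroyl chloride forms the hindered C15–O ester bond intermolecularly on a simple fragment, where excess reagent and heat can be used.

Step 13
Reactants: 19 tertiary benzoate diester (aryl bromide)
Product: 20 aryl pinacol boronate
Conditions: B2pin2, PdCl2(dppf) (5 mol%), KOAc, 1,4-dioxane, 85 °C
Reagents that add atoms: bis(pinacolato)diboron, CC1(C)OB(OC1(C)C)B1OC(C)(C)C(C)(C)O1
Why: Miyaura borylation converts the aryl bromide into the boronic ester and tolerates both esters and the aryl silyl ether.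

Step 14
Reactants: 20 aryl pinacol boronate tert-butyl ester
Product: 21 2-(aroyloxy)isobutyric acid boronate
Conditions: CF3CO2H/CH2Cl2 (1:4), 0 °C to rt
Reagents that add atoms: none
Why: Acidolysis removes only the tert-butyl ester (loss of isobutene), since ionisation of the other tertiary ester is disfavoured by its α-carboxyl group, and the boronate and aryl silyl ether are stable to the acid.

Step 15
Reactants: 13 ring A allylic acetate with protected bromohydrin chain, 21 boronate acid
Product: 22 seco acid with C1–aryl bond and terminal alkene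
Conditions: Pd(PPh3)4 (10 mol%), K2CO3, 1,4-dioxane/H2O, 70 °C
Reagents that add atoms: none
Why: In this allyl–aryl Suzuki–Miyaura coupling, zerovalent palladium ionises the allylic acetate to a π-allyl complex that should couple with the arylboronate at the less hindered primary terminus C1, keeping the tetrasubstituted alkene, while the secondary alkyl bromides are inert.

Step 16
Reactants: 22 seco acid with terminal alkene
Product: 23 seco acid with C14 aldehyde
Conditions: OsO4 (2 mol%), NaIO4, 2,6-lutidine, 1,4-dioxane/H2O, rt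
Reagents that add atoms: sodium periodate, [Na+].[O-]I(=O)(=O)=O
Why: Lemieux–Johnson cleavage should act on the unhindered monosubstituted alkene much faster than on the hindered tetrasubstituted ring alkene and unmasks the C14 aldehyde only after the C11 oxygen has been protected.

Step 17
Reactants: 23 seco acid with C14 aldehyde
Product: 26 16-membered macrolide with C14 hydroxyl (both C14 epimers), via N-acyloxyphthalimide 24 (not isolated), via trimethylsilyl ether 25 (not isolated)
Conditions: N-hydroxyphthalimide, i-PrN=C=N-i-Pr, CH2Cl2, rt; then syringe-pump addition to CrCl2 (6 equiv), Me3SiCl (3 equiv), THF/DMF (final 2 mM), rt; then aq. citric acid, THF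
Reagents that add atoms: none
Why: Proposed new method: divalent chromium should reduce the N-acyloxyphthalimide 24 by single-electron transfer, CO2 and phthalimide anion are lost, and the tertiary α-acyloxy radical at C15 is captured by a second CrCl2 as an alkylchromium of trivalent chromium, which adds to the C14 aldehyde by the carbonyl-selective, ester-tolerant pathway of Nozaki–Hiyama–Kishi chemistry. The closest known reaction type is the intermolecular chromium-mediated decarboxylative addition of redox-active esters to aldehydes, and Nozaki–Hiyama–Kishi macrocyclisation itself is well precedented for vinyl and allyl halides. The closure is a 16-exo-trig addition that forms the C14–C15 bond and with it the 16-membered macrolide ring and its tertiary benzoate, without esterifying a hindered tertiary alcohol. The new carbinol centre C14 has only remote stereocentres to guide it and is not controlled here; it is erased in step 18 and reset by the catalyst in step 19. The step needs chemoselectivity for the activated ester over the two secondary C–Br bonds and the ring alkene (CrCl2 without a cobalt or nickel co-catalyst should not reduce unactivated alkyl bromides), ring closure over oligomerisation (slow addition at high dilution), and suppression of 1,2-acyl migration from the tertiary to the new secondary oxygen, which Me3SiCl secures by silylating the chromium alkoxide as it forms.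

Step 18
Reactants: 26 macrolide C14 alcohol (epimers)
Product: 27 macrolide C14 ketone
Conditions: Dess–Martin periodinane, NaHCO3, CH2Cl2, 0 °C to rt
Reagents that add atoms: none
Why: Dess–Martin oxidation under buffered conditions converts both epimers into one α-acyloxy ketone and so removes the uncontrolled stereocentre.

Step 19
Reactants: 27 macrolide C14 ketone
Product: 28 (14R)-hydroxy macrolide
Conditions: (S)-2-methyl-CBS-oxazaborolidine (1 equiv), catecholborane, toluene/CH2Cl2, −78 °C
Reagents that add atoms: none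
Why: Corey–Bakshi–Shibata reduction should treat the quaternary C15 as the large and the C13 methylene as the small substituent, so the (S)-catalyst delivers hydride to give the (14R)-alcohol, and catecholborane spares the ring alkene.

Step 20
Reactants: 28 (14R)-hydroxy macrolide
Product: 30 bis-silylated target with (14R)-bromide, via dioxolanylium triflate 29 (not isolated)
Conditions: Tf2O, 2,6-di-tert-butyl-4-methylpyridine, CH2Cl2, −78 °C; then Bu4NBr, ClCH2CH2Cl, −78 to 40 °C
Reagents that add atoms: tetrabutylammonium bromide, CCCC[N+](CCCC)(CCCC)CCCC.[Br-]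
Why: Triflation triggers anchimeric displacement by the neighbouring benzoate carbonyl (inversion at C14) to the 2-aryl-1,3-dioxolan-2-ylium ion 29, which bromide should open by SN2 at the secondary C14 (second inversion, net retention) as in the Hanessian–Hullar bromo-benzoate formation, while any tertiary bromide from attack at C15 is expected to re-ionise and funnel to the more stable secondary bromide–tertiary ester.

Step 21
Reactants: 30 bis-silylated target
Product: 31 target macrolide CNP0153321.1
Conditions: HF·pyridine, pyridine, THF, 0 °C to rt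
Reagents that add atoms: none
Why: Fluoride cleavage of the tertiary triethylsilyl ether and the aryl triisopropylsilyl ether under non-basic conditions frees the alcohol and the phenol without closing the bromohydrin to an epoxide or opening the lactone.

**Compound list**
1 | (2E,6E)-farnesyl acetate, (2E,6E)-3,7,11-trimethyldodeca-2,6,10-trien-1-yl acetate | CC(=O)OC/C=C(\C)CC/C=C(\C)CCC=C(C)C | starting material
2 | (2E,6E,10E)-12-hydroxy-3,7,11-trimethyldodeca-2,6,10-trien-1-yl acetate | CC(=O)OC/C=C(\C)CC/C=C(\C)CC/C=C(\C)CO | intermediate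
3 | (2E,6E,10E)-12-[(tert-butyldiphenylsilyl)oxy]-3,7,11-trimethyldodeca-2,6,10-trien-1-yl acetate | CC(=O)OC/C=C(\C)CC/C=C(\C)CC/C=C(\C)CO[Si](c1ccccc1)(c1ccccc1)C(C)(C)C | intermediate
4 | (2E,10E)-(6R,7R)-6,7-epoxy-12-[(tert-butyldiphenylsilyl)oxy]-3,7,11-trimethyldodeca-2,10-dien-1-yl acetate | CC(=O)OC/C=C(\C)CC[C@H]1O[C@]1(C)CC/C=C(\C)CO[Si](c1ccccc1)(c1ccccc1)C(C)(C)C | intermediate
5 | (2E,10E)-(6S,7R)-6-bromo-7-hydroxy-12-[(tert-butyldiphenylsilyl)oxy]-3,7,11-trimethyldodeca-2,10-dien-1-yl acetate | CC(=O)OC/C=C(\C)CC[C@H](Br)[C@](C)(O)CC/C=C(\C)CO[Si](c1ccccc1)(c1ccccc1)C(C)(C)C | intermediate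
6 | {(5S,6S)-5-bromo-6-[(3E)-5-[(tert-butyldiphenylsilyl)oxy]-4-methylpent-3-en-1-yl]-2,6-dimethylcyclohex-1-en-1-yl}methyl acetate | CC1=C(COC(C)=O)[C@](C)(CC/C=C(\C)CO[Si](c2ccccc2)(c2ccccc2)C(C)(C)C)[C@@H](Br)CC1 | intermediate
7 | {(5S,6S)-5-bromo-6-[(3E)-5-hydroxy-4-methylpent-3-en-1-yl]-2,6-dimethylcyclohex-1-en-1-yl}methyl acetate | CC1=C(COC(C)=O)[C@](C)(CC/C=C(\C)CO)[C@@H](Br)CC1 | intermediate
8 | [(5S,6S)-5-bromo-6-{2-[(2S,3S)-3-(hydroxymethyl)-3-methyloxiran-2-yl]ethyl}-2,6-dimethylcyclohex-1-en-1-yl]methyl acetate | CC1=C(COC(C)=O)[C@](C)(CC[C@@H]2O[C@@]2(C)CO)[C@@H](Br)CC1 | intermediate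
9 | allylmagnesium bromide | C=CC[Mg]Br | starting material
10 | trifluoromethanesulfonate of the primary alcohol of 8 (epoxy triflate) | CC1=C(COC(C)=O)[C@](C)(CC[C@@H]2O[C@@]2(C)COS(=O)(=O)C(F)(F)F)[C@@H](Br)CC1 | intermediate
11 | [(5S,6S)-5-bromo-6-{2-[(2S,3S)-3-(but-3-en-1-yl)-3-methyloxiran-2-yl]ethyl}-2,6-dimethylcyclohex-1-en-1-yl]methyl acetate | CC1=C(COC(C)=O)[C@](C)(CC[C@@H]2O[C@@]2(C)CCC=C)[C@@H](Br)CC1 | intermediate
12 | {(5S,6S)-5-bromo-6-[(3R,4S)-3-bromo-4-hydroxy-4-methyloct-7-en-1-yl]-2,6-dimethylcyclohex-1-en-1-yl}methyl acetate | CC1=C(COC(C)=O)[C@](C)(CC[C@@H](Br)[C@@](C)(O)CCC=C)[C@@H](Br)CC1 | intermediate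
13 | {(5S,6S)-5-bromo-6-[(3R,4S)-3-bromo-4-methyl-4-[(triethylsilyl)oxy]oct-7-en-1-yl]-2,6-dimethylcyclohex-1-en-1-yl}methyl acetate | CC1=C(COC(C)=O)[C@](C)(CC[C@@H](Br)[C@@](C)(O[Si](CC)(CC)CC)CCC=C)[C@@H](Br)CC1 | intermediate
14 | 3-bromo-4-hydroxybenzoic acid | OC(=O)c1ccc(O)c(Br)c1 | starting material
15 | triisopropylsilyl 3-bromo-4-[(triisopropylsilyl)oxy]benzoate | CC(C)[Si](C(C)C)(C(C)C)OC(=O)c1ccc(O[Si](C(C)C)(C(C)C)C(C)C)c(Br)c1 | intermediate
16 | 3-bromo-4-[(triisopropylsilyl)oxy]benzoic acid | OC(=O)c1ccc(O[Si](C(C)C)(C(C)C)C(C)C)c(Br)c1 | intermediate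
17 | tert-butyl 2-hydroxy-2-methylpropanoate | CC(C)(C)OC(=O)C(C)(C)O | starting material
18 | 3-bromo-4-[(triisopropylsilyl)oxy]benzoyl chloride | ClC(=O)c1ccc(O[Si](C(C)C)(C(C)C)C(C)C)c(Br)c1 | intermediate
19 | 1-(tert-butoxy)-2-methyl-1-oxopropan-2-yl 3-bromo-4-[(triisopropylsilyl)oxy]benzoate | CC(C)(C)OC(=O)C(C)(C)OC(=O)c1ccc(O[Si](C(C)C)(C(C)C)C(C)C)c(Br)c1 | intermediate
20 | 1-(tert-butoxy)-2-methyl-1-oxopropan-2-yl 3-(4,4,5,5-tetramethyl-1,3,2-dioxaborolan-2-yl)-4-[(triisopropylsilyl)oxy]benzoate | CC(C)(C)OC(=O)C(C)(C)OC(=O)c1ccc(O[Si](C(C)C)(C(C)C)C(C)C)c(c1)B2OC(C)(C)C(C)(C)O2 | intermediate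
21 | 2-methyl-2-({3-(4,4,5,5-tetramethyl-1,3,2-dioxaborolan-2-yl)-4-[(triisopropylsilyl)oxy]benzoyl}oxy)propanoic acid | OC(=O)C(C)(C)OC(=O)c1ccc(O[Si](C(C)C)(C(C)C)C(C)C)c(c1)B2OC(C)(C)C(C)(C)O2 | intermediate
22 | 2-{[3-({(5S,6S)-5-bromo-6-[(3R,4S)-3-bromo-4-methyl-4-[(triethylsilyl)oxy]oct-7-en-1-yl]-2,6-dimethylcyclohex-1-en-1-yl}methyl)-4-[(triisopropylsilyl)oxy]benzoyl]oxy}-2-methylpropanoic acid | CC1=C(Cc2cc(ccc2O[Si](C(C)C)(C(C)C)C(C)C)C(=O)OC(C)(C)C(O)=O)[C@](C)(CC[C@@H](Br)[C@@](C)(O[Si](CC)(CC)CC)CCC=C)[C@@H](Br)CC1 | intermediate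
23 | 2-{[3-({(5S,6S)-5-bromo-6-[(3R,4S)-3-bromo-4-methyl-7-oxo-4-[(triethylsilyl)oxy]heptyl]-2,6-dimethylcyclohex-1-en-1-yl}methyl)-4-[(triisopropylsilyl)oxy]benzoyl]oxy}-2-methylpropanoic acid | CC1=C(Cc2cc(ccc2O[Si](C(C)C)(C(C)C)C(C)C)C(=O)OC(C)(C)C(O)=O)[C@](C)(CC[C@@H](Br)[C@@](C)(O[Si](CC)(CC)CC)CCC=O)[C@@H](Br)CC1 | intermediate
24 | N-acyloxyphthalimide (1,3-dioxoisoindolin-2-yl ester) of acid 23 | CC1=C(Cc2cc(ccc2O[Si](C(C)C)(C(C)C)C(C)C)C(=O)OC(C)(C)C(=O)ON2C(=O)c3ccccc3C2=O)[C@](C)(CC[C@@H](Br)[C@@](C)(O[Si](CC)(CC)CC)CCC=O)[C@@H](Br)CC1 | intermediate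
25 | (6S,7S,10R,11S)-macrolide with C14 O-trimethylsilyl (C14 epimers), 11-O-triethylsilyl, phenol O-triisopropylsilyl | CC1=C2Cc3cc(ccc3O[Si](C(C)C)(C(C)C)C(C)C)C(=O)OC(C)(C)C(O[Si](C)(C)C)CC[C@](C)(O[Si](CC)(CC)CC)[C@H](Br)CC[C@]2(C)[C@@H](Br)CC1 | intermediate
26 | (6S,7S,10R,11S)-macrolide with free C14 hydroxyl (C14 epimers), 11-O-triethylsilyl, phenol O-triisopropylsilyl | CC1=C2Cc3cc(ccc3O[Si](C(C)C)(C(C)C)C(C)C)C(=O)OC(C)(C)C(O)CC[C@](C)(O[Si](CC)(CC)CC)[C@H](Br)CC[C@]2(C)[C@@H](Br)CC1 | intermediate
27 | (6S,7S,10R,11S)-macrolide C14 ketone, 11-O-triethylsilyl, phenol O-triisopropylsilyl | CC1=C2Cc3cc(ccc3O[Si](C(C)C)(C(C)C)C(C)C)C(=O)OC(C)(C)C(=O)CC[C@](C)(O[Si](CC)(CC)CC)[C@H](Br)CC[C@]2(C)[C@@H](Br)CC1 | intermediate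
28 | (6S,7S,10R,11S,14R)-14-hydroxy macrolide, 11-O-triethylsilyl, phenol O-triisopropylsilyl | CC1=C2Cc3cc(ccc3O[Si](C(C)C)(C(C)C)C(C)C)C(=O)OC(C)(C)[C@H](O)CC[C@](C)(O[Si](CC)(CC)CC)[C@H](Br)CC[C@]2(C)[C@@H](Br)CC1 | intermediate
29 | 2-aryl-4,4-dimethyl-1,3-dioxolan-2-ylium triflate spanning C15–O and C14–O, C14 inverted to (S) | CC1=C2Cc3cc(ccc3O[Si](C(C)C)(C(C)C)C(C)C)C4=[O+][C@H](C(C)(C)O4)CC[C@](C)(O[Si](CC)(CC)CC)[C@H](Br)CC[C@]2(C)[C@@H](Br)CC1.[O-]S(=O)(=O)C(F)(F)F | intermediate
30 | (6S,7S,10R,11S,14R)-tribromo macrolide, 11-O-triethylsilyl, phenol O-triisopropylsilyl | CC1=C2Cc3cc(ccc3O[Si](C(C)C)(C(C)C)C(C)C)C(=O)OC(C)(C)[C@H](Br)CC[C@](C)(O[Si](CC)(CC)CC)[C@H](Br)CC[C@]2(C)[C@@H](Br)CC1 | intermediate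
31 | CNP0153321.1, (6S,7S,10R,11S,14R)-6,10,14-tribromo-11-hydroxy 16-membered 4-hydroxybenzoate macrolide | CC1=C2Cc3cc(ccc3O)C(=O)OC(C)(C)[C@H](Br)CC[C@](C)(O)[C@H](Br)CC[C@]2(C)[C@@H](Br)CC1 | target

**Step count**
Total steps: 21. Longest linear sequence: 17 steps (steps 1–10, then 15–21); steps 11–14 build the arene fragment in parallel.

**Three steps most likely to fail**

Step 17 (Proposed new method). The tertiary α-acyloxy radical may be reduced by hydrogen-atom abstraction to the isopropyl ester, or may react intermolecularly (oligomerisation), before the ring closes; pinacol coupling of the aldehyde may also compete. The fallback gives up C–C ring closure and closes the macrolide at the C15–O bond by known epoxide chemistry. It sets out from 13 and 16. Miyaura borylation of 16 would give 3-(pinacolboryl)-4-[(triisopropylsilyl)oxy]benzoic acid F1, and its Suzuki–Miyaura coupling with 13 the seco benzoic acid F2. Lemieux–Johnson cleavage would give the aldehyde F3, and Wittig olefination with isopropylidenetriphenylphosphorane the prenyl seco acid F4. Shi epoxidation with the D-fructose-derived ketone would give the (14R)-14,15-epoxide F5. Acid-catalysed (camphorsulfonic acid, high dilution) intramolecular opening of the trisubstituted epoxide by the carboxylic acid at the tertiary C15 would then give the (14R)-hydroxy macrolide 28, where the route continues with step 20.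

Step 20. Bromide may open the acyloxonium ion at the tertiary C15 (ring contraction to the secondary benzoate with a tertiary bromide), the ion may lose a proton to an isopropenyl group, and equilibration to the secondary bromide may be slow. The fallback puts bromine on C14 before the ester exists. It sets out from 13 and passes through the prenyl seco acid F4 (made as in the first fallback). Shi epoxidation with the enantiomeric, L-fructose-derived ketone would give the (14S)-epoxide F6, and Li2NiBr4 the (14R)-bromo-15-hydroxy seco acid F7. Ionisation of the tertiary alcohol (CF3SO3H cat., (CF3)2CHOH, high dilution) would give the enantiopure bromonium ion, which the carboxylic acid opens at the tertiary C15 with bromolactonisation regiochemistry. This gives 30 directly, and the route resumes at step 21.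

Step 5. The tertiary C3 cation may lose a C4 or methyl proton instead of the C2 proton, giving the endocyclic trisubstituted or exocyclic alkene isomers, and bromonium transfer between alkenes may erode enantiopurity. The fallback converges the isomers through conjugation. It sets out from 5: the same ionisation gives the ring-closed acetates as a double-bond isomer mixture F8 (drawn as the C3=C4 isomer). K2CO3/MeOH would give the alcohols F9, and Dess–Martin oxidation the β,γ-unsaturated aldehydes F10. DBU would isomerise all of them to the conjugated tetrasubstituted enal F11 (the α- to β-cyclocitral type of isomerisation). Luche reduction (NaBH4, CeCl3) would give the allylic alcohol F12, and acetylation (Ac2O, pyridine) returns 6.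

**Further compounds**
F1 | step 17 | 3-(4,4,5,5-tetramethyl-1,3,2-dioxaborolan-2-yl)-4-[(triisopropylsilyl)oxy]benzoic acid | OC(=O)c1ccc(O[Si](C(C)C)(C(C)C)C(C)C)c(c1)B2OC(C)(C)C(C)(C)O2
F2 | step 17 | 3-({(5S,6S)-5-bromo-6-[(3R,4S)-3-bromo-4-methyl-4-[(triethylsilyl)oxy]oct-7-en-1-yl]-2,6-dimethylcyclohex-1-en-1-yl}methyl)-4-[(triisopropylsilyl)oxy]benzoic acid | CC1=C(Cc2cc(ccc2O[Si](C(C)C)(C(C)C)C(C)C)C(O)=O)[C@](C)(CC[C@@H](Br)[C@@](C)(O[Si](CC)(CC)CC)CCC=C)[C@@H](Br)CC1
F3 | step 17 | C14 aldehyde of F2 (7-oxoheptyl chain) | CC1=C(Cc2cc(ccc2O[Si](C(C)C)(C(C)C)C(C)C)C(O)=O)[C@](C)(CC[C@@H](Br)[C@@](C)(O[Si](CC)(CC)CC)CCC=O)[C@@H](Br)CC1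
F4 | step 17 | prenyl seco acid (C14=C15 isopropylidene alkene) | CC1=C(Cc2cc(ccc2O[Si](C(C)C)(C(C)C)C(C)C)C(O)=O)[C@](C)(CC[C@@H](Br)[C@@](C)(O[Si](CC)(CC)CC)CCC=C(C)C)[C@@H](Br)CC1
F5 | step 17 | (14R)-14,15-epoxy seco acid | CC1=C(Cc2cc(ccc2O[Si](C(C)C)(C(C)C)C(C)C)C(O)=O)[C@](C)(CC[C@@H](Br)[C@@](C)(O[Si](CC)(CC)CC)CC[C@H]3OC3(C)C)[C@@H](Br)CC1
F6 | step 20 | (14S)-14,15-epoxy seco acid | CC1=C(Cc2cc(ccc2O[Si](C(C)C)(C(C)C)C(C)C)C(O)=O)[C@](C)(CC[C@@H](Br)[C@@](C)(O[Si](CC)(CC)CC)CC[C@@H]3OC3(C)C)[C@@H](Br)CC1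
F7 | step 20 | (14R)-14-bromo-15-hydroxy seco acid | CC1=C(Cc2cc(ccc2O[Si](C(C)C)(C(C)C)C(C)C)C(O)=O)[C@](C)(CC[C@@H](Br)[C@@](C)(O[Si](CC)(CC)CC)CC[C@@H](Br)C(C)(C)O)[C@@H](Br)CC1
F8 | step 5 | double-bond isomer of 6 with the ring alkene between C3 and C4 (C2 epimers; stands for the isomer mixture) | CC1=CC[C@H](Br)[C@@](C)(CC/C=C(\C)CO[Si](c2ccccc2)(c2ccccc2)C(C)(C)C)C1COC(C)=O
F9 | step 5 | primary alcohol from deacetylation of F8 | CC1=CC[C@H](Br)[C@@](C)(CC/C=C(\C)CO[Si](c2ccccc2)(c2ccccc2)C(C)(C)C)C1CO
F10 | step 5 | β,γ-unsaturated aldehyde from oxidation of F9 | CC1=CC[C@H](Br)[C@@](C)(CC/C=C(\C)CO[Si](c2ccccc2)(c2ccccc2)C(C)(C)C)C1C=O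
F11 | step 5 | (5S,6S)-5-bromo-6-[(3E)-5-[(tert-butyldiphenylsilyl)oxy]-4-methylpent-3-en-1-yl]-2,6-dimethylcyclohex-1-ene-1-carbaldehyde | CC1=C(C=O)[C@](C)(CC/C=C(\C)CO[Si](c2ccccc2)(c2ccccc2)C(C)(C)C)[C@@H](Br)CC1
F12 | step 5 | {(5S,6S)-5-bromo-6-[(3E)-5-[(tert-butyldiphenylsilyl)oxy]-4-methylpent-3-en-1-yl]-2,6-dimethylcyclohex-1-en-1-yl}methanol | CC1=C(CO)[C@](C)(CC/C=C(\C)CO[Si](c2ccccc2)(c2ccccc2)C(C)(C)C)[C@@H](Br)CC1
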